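The ratio of starting material to free catalyst as charged in the flask is 500, and a charge of 2.0 mM still leaves that ratio at 50.0. Catalyst is a trace at either charge, so the bench rule is tried here: at a fixed conversion, with the other charges held, rate scales with catalyst charged.

common to all: starting material 0.10 M; free catalyst 0.20 mM

| run | partner | remark |
|---|---|---|
| ash | 0.50 M | the very flask that is asked about, followed so far |
| flask | 0.500 M |  |

ash run (percent of the starting material charged): time / min: product / % = 0.417: 2.0; 1.00: 5.6; 2.00: 11.0; 3.00: 15.3

(readings scatter by 0.3 percentage points)

- no earlier run changes the charge of free catalyst; that part of a forecast is a guess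

* factor on the rate of making product when 50 % of the starting material are converted if free catalyst is charged twice over
* factor on the rate when 50 % of the starting material are converted if free catalyst is charged at 2.0 mM instead

The ash run is this same flask, followed so far. Its last reading is 15.3 % of product at 3.00 min. That is a mean rate per catalyst charged of 25.5 min⁻¹, the turnover frequency. Half conversion costs each catalyst 250 turnovers, so this frequency, held steady, gives a reckoned time to half conversion of 9.80 min.

| free catalyst | turnovers to half conversion | time at that frequency | factor on rate |
|---|---|---|---|
| 0.20 mM | 250 | 9.80 min | 1 |
| 0.400 mM | 125 | 4.90 min | 2 |
| 2.0 mM | 25.0 | 0.980 min | 10.0 |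

The rule freezes the partner. If one partner goes per product, half conversion costs 10.0 % of its charge, which looks harmless. The border lies with any loss that runs on the clock rather than on conversion. In this reckoning the 2.0 mM flask arrives ten times sooner, which leaves such a loss less time. The ash readings end at a third of the reckoned time and are readings of product, not of partner, so they give no direct measure of such a loss. The reckoning here stays with the table's factors.

The forecast gave 1.9 and 8, lower than this reckoning, in its words “I shade the estimates slightly below proportional and keep the ranges wide”.

The simulation gives 2.33 and 12.8.

    partner + free catalyst → catalyst intermediate A (k = 120 L mol⁻¹ min⁻¹)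
    starting material + catalyst intermediate A → catalyst intermediate B (k = 77000 L mol⁻¹ min⁻¹)
    catalyst intermediate B ⇌ by-product + catalyst intermediate C (K = 0.240 M, k = 51.0 min⁻¹)
    catalyst intermediate C → free catalyst + product (k = 4400 min⁻¹)
    partner → decomposed reagent (k = 0.0440 min⁻¹)

The 0.20 mM flask reaches half conversion at 10.6 min, later than the reckoned 9.80 min, while the partner's half-life by decomposition alone is 15.8 min. At 10.0 min the flask holds 0.168 M of decomposed reagent against 0.0475 M of by-product, with 57 % of the partner left. Over the 0.980 min that the turnover frequency gives the 2.0 mM flask, decomposition spares 95.8 % of the partner. In that flask, free catalyst is 49.0 % of the catalyst at half conversion, and the rate per catalyst charged at that conversion is 1.28 times that of the 0.20 mM flask.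

The readings were generated by integration for substances that don't exist; scatter was added.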